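**Retrosynthetic overview**
1. The target is the 8α-formate of (13S)-8α-hydroxylabdan-15-oic acid. The formyl group, the C15 oxidation level and the C9–C11 bond are removed first, which leads to a trans-fused bicyclic ketone (carbonyl at C9) and a C11–C16 iodide made from methyl hydrogen (R)-3-methylglutarate (source of C13).
2. Feature used: in ring A the quaternary carbons C4 and C10 flank the ring-fusion carbon C5. C2–C3 is the ring-A bond farthest from this crowded array, and closing it as C2=C3 needs only a vinyl group on C4 and an allyl group on C10 (ring-closing metathesis).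
3. The metathesis precursor is ring B alone: a cyclohexanone carrying methyl and allyl on C10 and a 1,1-dimethylallyl group on C5, with the two arms trans.
4. Ring B comes from (R)-carvone. C4–C5 is made by Mukaiyama–Michael addition anti to the isopropenyl group, C1–C10 by alkylation of the stored enolate anti to the new arm, and the isopropenyl group is then excised.
5. Ring order: ring B is bought and ring A is closed in step 9. C8 (methyl, oxygen) and C9 (side chain, hydrogen) are then built on the C9 ketone.

Key step: step 9

Remark: labdane numbering is used for all intermediates and β is the face of the C10 methyl group; the carbinol epimers formed in step 6 and the alkene isomers formed in step 18 are carried as mixtures because steps 7 and 20 erase these elements.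

**Step 1**
Reactants: 1 (R)-(−)-carvone; 2 methyl trimethylsilyl dimethylketene acetal
Product: 3 methyl 2-methyl-2-[(1R,5R)-2-methyl-5-(prop-1-en-2-yl)-3-(trimethylsilyloxy)cyclohex-2-en-1-yl]propanoate
Conditions: Ph3CSbCl6 (5 mol %), CH2Cl2, −78 °C; pyridine quench, aq NaHCO3 wash
Reagents that add atoms: none
Why: Mukaiyama–Michael addition under trityl-cation catalysis, in which the ketene acetal attacks the enone β-carbon (C5) axially on the face opposite the pseudo-equatorial isopropenyl group, which sets C5, and silyl transfer to the C9 oxygen stores the C9=C10 enolate regiochemistry that a protic work-up would lose.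

**Step 2**
Reactants: 3 enol silane; 4 3-bromo-1-(trimethylsilyl)prop-1-yne
Product: 6 methyl 2-methyl-2-{(1R,2S,5R)-2-methyl-3-oxo-5-(prop-1-en-2-yl)-2-[3-(trimethylsilyl)prop-2-yn-1-yl]cyclohexyl}propanoate, via potassium enolate 5 (not isolated)
Conditions: t-BuOK (1.0 equiv), THF, −20 °C; then 4, −78 → 0 °C
Reagents that add atoms: none
Why: Alkoxide cleavage of the enol silane releases the regiodefined tetrasubstituted enolate without touching the hindered ester, and its SN2 alkylation takes place at C10 on the α face, axial and anti to the pseudo-axial C5 arm, so that C1 is α and the methyl group β, while the C-silyl cap removes the acidic alkyne hydrogen and blocks SN2′ attack.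

**Step 3**
Reactants: 6 alkylated keto ester
Product: 8 methyl 2-methyl-2-{(1R,2S)-2-methyl-3-oxo-2-[3-(trimethylsilyl)prop-2-yn-1-yl]cyclohexyl}propanoate, via methoxy hydroperoxide 7 (not isolated)
Conditions: O3, MeOH, −78 °C (Sudan Red 7B end point), Ar purge; PhSH (1.5 equiv), FeSO4·7H2O (1.2 equiv), −78 °C → rt
Reagents that add atoms: none
Why: Ozonolytic hydrodealkenylation, in which the electron-rich 1,1-disubstituted alkene is ozonised much faster than the silylated alkyne, methanol traps the carbonyl oxide as 7, divalent iron cleaves its O–O bond, the alkoxyl radical loses methyl acetate by β-scission and the secondary C7 radical takes hydrogen from PhSH, while the silyl cap slows thiyl addition to the triple bond and no stereocentre is touched.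

**Step 4**
Reactants: 8 silyl alkyne
Product: 9 methyl 2-methyl-2-[(1R,2S)-2-methyl-3-oxo-2-(prop-2-yn-1-yl)cyclohexyl]propanoate
Conditions: K2CO3 (0.2 equiv), MeOH, rt
Reagents that add atoms: none
Why: Carbonate-catalysed methanolysis of the C(sp)–Si bond is the standard alkyne deprotection, and retro-Michael cleavage or epimerisation cannot occur because C10 bears no hydrogen.

**Step 5**
Reactants: 9 terminal alkyne
Product: 10 methyl 2-methyl-2-[(1R,2S)-2-methyl-3-oxo-2-(prop-2-en-1-yl)cyclohexyl]propanoate
Conditions: H2 (1 atm), Pd/CaCO3 poisoned with Pb(OAc)2, quinoline, EtOAc, rt, stopped after one equivalent of H2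
Reagents that add atoms: none
Why: Semihydrogenation on lead-poisoned palladium stops at the alkene, and it is run here, before the second vinyl group exists, so that no other C=C bond competes.

**Step 6**
Reactants: 10 allyl keto ester
Product: 11 (2S,3S)-3-(1-hydroxy-2-methylpropan-2-yl)-2-methyl-2-(prop-2-en-1-yl)cyclohexan-1-ol (both C1 epimers)
Conditions: LiAlH4, THF, 0 °C → rt; then H2O, aq NaOH
Reagents that add atoms: none
Why: Hydride reduction takes the hindered ester to the neopentyl alcohol and unavoidably the ketone to the carbinol, whose configuration is irrelevant because step 7 removes it.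

**Step 7**
Reactants: 11 diol
Product: 12 2-methyl-2-[(1S,2S)-2-methyl-3-oxo-2-(prop-2-en-1-yl)cyclohexyl]propanal
Conditions: (COCl)2, DMSO, CH2Cl2, −78 °C; Et3N, → 0 °C
Reagents that add atoms: none
Why: Swern oxidation activates both hydroxyl groups at low temperature before base is added, so that ketone and aldehyde form together and lactol formation followed by over-oxidation to a lactone is avoided.

**Step 8**
Reactants: 12 keto aldehyde
Product: 13 (2S,3S)-2-methyl-3-(2-methylbut-3-en-2-yl)-2-(prop-2-en-1-yl)cyclohexan-1-one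
Conditions: Ph3PCH3Br (1.2 equiv), t-BuOK (1.1 equiv), THF, 0 °C; then 12, −78 → 0 °C
Reagents that add atoms: methyltriphenylphosphonium bromide, C[P+](c1ccccc1)(c1ccccc1)c1ccccc1.[Br-]
Why: Wittig methylenation distinguishes the two carbonyl groups because the non-enolisable aldehyde reacts with the ylide at low temperature whereas the cyclohexanone next to quaternary C10 needs far more forcing conditions.

**Step 9**
Reactants: 13 diene ketone
Product: 14 (4aS,8aS)-5,5,8a-trimethyl-3,4,4a,5,8,8a-hexahydronaphthalen-1(2H)-one
Conditions: (H2IMes)(PCy3)Cl2Ru=CHPh (second-generation Grubbs catalyst, 5 mol %), 1,4-benzoquinone (10 mol %), CH2Cl2 (0.005 M), reflux, Ar sparge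
Reagents that add atoms: none
Why: Ring-closing alkene metathesis: the ruthenium benzylidene first exchanges with the unhindered allyl terminus on C10 to give a C2 alkylidene, this adds across the neopentyl vinyl group on C4 in a [2+2] sense, and cycloreversion of the ruthenacyclobutane gives C2=C3 and a ruthenium methylidene that carries the chain while ethylene escapes. The closest known reaction type is the ruthenium-carbene closure of octa-1,7-dienes to cyclohexenes, including dienes in which one vinyl group sits on a quaternary carbon. Ring A closes as a six-membered carbocycle with the new alkene endocyclic, and the trans ring fusion is inherited because C5 and C10 are not touched. No stereocentre is formed. The step needs cyclisation to win over dimerisation through the allyl group and over allyl-to-propenyl isomerisation; high dilution, the gem-dimethyl group on C4, the reluctance of the neopentyl vinyl group to react intermolecularly and the gauche relation of the two arms in the diequatorial chair favour closure, and 1,4-benzoquinone intercepts ruthenium hydrides. The C9 ketone is a spectator that this catalyst tolerates.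

**Step 10**
Reactants: 14 octalone
Product: 16 (2R,4aS,8aS)-2,5,5,8a-tetramethyl-3,4,4a,5,8,8a-hexahydronaphthalen-1(2H)-one, via lithium enolate 15 (not isolated)
Conditions: LiN(i-Pr)2, THF, −78 °C; MeI, −78 → 0 °C
Reagents that add atoms: iodomethane, CI
Why: Kinetic enolate alkylation is regiochemically unambiguous because only C8 carries α-hydrogens, and the methyl group should enter opposite the axial C10 methyl (8α, equatorial), a centre that step 11 makes planar again.

**Step 11**
Reactants: 16 8-methyl octalone
Product: 18 (2R,4aS,8aS)-2-hydroxy-2,5,5,8a-tetramethyl-3,4,4a,5,8,8a-hexahydronaphthalen-1(2H)-one, via potassium enolate 17 (not isolated)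
Conditions: KN(SiMe3)2, THF, −78 → 0 °C; 2-(phenylsulfonyl)-3-phenyloxaziridine, −78 °C; aq NH4Cl
Reagents that add atoms: 2-(phenylsulfonyl)-3-phenyloxaziridine, O=S(=O)(c1ccccc1)N1OC1c1ccccc1
Why: Enolate hydroxylation with an N-sulfonyloxaziridine (Davis oxidation), in which the β face of the C8=C9 enolate is screened by the C10 methyl group that would be syn-axial to a β reagent, so that oxygen is delivered to the α face and C8 is set as 8α-OH with 8β-CH3, while the isolated C2=C3 alkene is inert to this oxidant.

**Step 12**
Reactants: 18 α-hydroxy ketone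
Product: 19 (2R,4aS,8aS)-2,5,5,8a-tetramethyl-2-(triethylsilyloxy)-3,4,4a,5,8,8a-hexahydronaphthalen-1(2H)-one
Conditions: Et3SiOTf, 2,6-lutidine, CH2Cl2, 0 °C → rt
Reagents that add atoms: triethylsilyl trifluoromethanesulfonate, CC[Si](CC)(CC)OS(=O)(=O)C(F)(F)F
Why: Silylation with a silyl triflate and a hindered pyridine base is the standard way to cap a tertiary alcohol, and it removes the acidic proton and the α-ketol rearrangement pathway before the organometallic step.

**Step 13**
Reactants: 20 methyl hydrogen (R)-3-methylglutarate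
Product: 21 methyl (3R)-5-hydroxy-3-methylpentanoate
Conditions: BH3·SMe2, THF, −10 °C → rt; then H2O
Reagents that add atoms: none
Why: Borane reduces the free carboxylic acid through its acyloxyborane much faster than the methyl ester, which differentiates the two arms at C13 without touching the stereocentre.

**Step 14**
Reactants: 21 hydroxy ester
Product: 22 methyl (3R)-5-(tert-butyldimethylsilyloxy)-3-methylpentanoate
Conditions: t-BuMe2SiCl, imidazole, CH2Cl2, rt
Reagents that add atoms: tert-butyldimethylsilyl chloride, CC(C)(C)[Si](C)(C)Cl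
Why: Standard silylation of a primary alcohol, carried out at once so that the hydroxy ester cannot lactonise, and the protected oxygen marks the future C15.

**Step 15**
Reactants: 22 silyloxy ester
Product: 23 (3S)-5-(tert-butyldimethylsilyloxy)-3-methylpentan-1-ol
Conditions: LiAlH4, Et2O, 0 °C; then H2O, aq NaOH
Reagents that add atoms: none
Why: Hydride reduction of the ester gives the alcohol at the future C11, and the silyl ether is stable to LiAlH4 at this temperature.

**Step 16**
Reactants: 23 alcohol
Product: 24 tert-butyl{[(3R)-5-iodo-3-methylpentyl]oxy}dimethylsilane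
Conditions: I2, PPh3, imidazole, CH2Cl2, 0 °C → rt
Reagents that add atoms: iodine, [I][I]
Why: Appel-type iodination of a primary alcohol proceeds through the alkoxyphosphonium salt by SN2 displacement two carbons away from C13.

**Step 17**
Reactants: 24 iodide; 19 silyloxy ketone
Product: 27 (13S)-15-(tert-butyldimethylsilyloxy)-8α-(triethylsilyloxy)-9-epi-labd-2-en-9β-ol (9R; C11 chain axial on the α face; OH equatorial on the β face), via alkyllithium 25 (not isolated), via alkylcerium dichloride 26 (not isolated)
Conditions: 24 (2 equiv), t-BuLi (4 equiv), Et2O–pentane, −78 °C; anhydrous CeCl3, THF, −78 °C; then 19, −78 → −30 °C; aq NH4Cl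
Reagents that add atoms: none
Why: Halogen–lithium exchange, transmetalation and organocerium 1,2-addition, in which ketone 19 has no α-hydrogen so that enolisation cannot compete, the oxophilic and weakly basic cerium reagent is the standard choice for crowded ketones and gives an alkoxide slow to accept the neighbouring silyl group, and attack should occur on the α face because the β side is flanked by the axial methyl groups on C8 and C10, a C9 configuration that step 18 erases.

**Step 18**
Reactants: 27 tertiary alcohol
Product: 29 (13S)-15-(tert-butyldimethylsilyloxy)-8α-(triethylsilyloxy)labda-2,9(11)-diene (E/Z mixture at C9=C11), via chlorosulfite 28 (not isolated)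
Conditions: SOCl2, pyridine, −30 → 0 °C
Reagents that add atoms: none
Why: Dehydration through the chlorosulfite with pyridine as base (E2-type elimination), in which C8 and C10 carry no hydrogen so that the C11 hydrogens are the only β-hydrogens and the exocyclic C9=C11 alkene is the only possible elimination product, while low temperature and excess pyridine are meant to keep the reaction away from a free C9 cation.

**Step 19**
Reactants: 29 bis-silyl ether
Product: 30 (13S)-labda-2,9(11)-diene-8α,15-diol (E/Z mixture at C9=C11)
Conditions: Bu4NF, THF, rt → 40 °C; then H2O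
Reagents that add atoms: none
Why: Fluoride cleaves both silyl ethers in one operation under non-acidic conditions that the tertiary allylic alcohol tolerates.

**Step 20**
Reactants: 30 diene diol
Product: 31 (13S)-labdane-8α,15-diol
Conditions: [Ir(cod)(PCy3)(py)]PF6 (10 mol %), H2 (1–4 atm), CH2Cl2, rt
Reagents that add atoms: none
Why: Hydroxyl-assisted homogeneous hydrogenation with the cationic iridium catalyst, known for hindered tri- and tetrasubstituted alkenes, in which the 8α-OH binds iridium on the α face and the β face is closed by the axial methyl groups on C8 and C10, so that hydrogen reaches C9 from the α face (9α-H, side chain equatorial) and C2=C3 is saturated in the same operation.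

**Step 21**
Reactants: 31 diol
Product: 33 (13S)-8α-hydroxylabdan-15-oic acid (labdanolic acid), via aldehyde 32 (not isolated)
Conditions: 2,2,6,6-tetramethylpiperidin-1-oxyl (20 mol %), PhI(OAc)2 (2.2 equiv), MeCN–H2O, rt
Reagents that add atoms: water, O
Why: Oxoammonium oxidation takes the primary alcohol through aldehyde 32 and its hydrate to the acid and cannot touch the tertiary 8α-OH.

**Step 22**
Reactants: 33 labdanolic acid
Product: 34 (3S)-5-[(1R,2R,4aS,8aS)-2-(formyloxy)-2,5,5,8a-tetramethyldecahydronaphthalen-1-yl]-3-methylpentanoic acid (target)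
Conditions: HCO2H, Ac2O, 55 °C, then cooled; 33, pyridine, CH2Cl2, 0 °C → rt; then H2O
Reagents that add atoms: formic acid, O=CO (delivered as acetic formic anhydride, CC(=O)OC=O)
Why: O-Formylation with acetic formic anhydride transfers the small and more electrophilic formyl group, is known to acylate tertiary alcohols under buffered conditions that avoid dehydration, leaves the C8–O bond and hence the C8 configuration intact, and any mixed anhydride formed at C15 is hydrolysed in the aqueous work-up.

**Compound list**
1 | (R)-(−)-carvone | CC1=CC[C@H](CC1=O)C(C)=C | starting material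
2 | methyl trimethylsilyl dimethylketene acetal | COC(O[Si](C)(C)C)=C(C)C | starting material
3 | methyl 2-methyl-2-[(1R,5R)-2-methyl-5-(prop-1-en-2-yl)-3-(trimethylsilyloxy)cyclohex-2-en-1-yl]propanoate | COC(=O)C(C)(C)[C@@H]1C[C@@H](C(C)=C)CC(O[Si](C)(C)C)=C1C | intermediate
4 | 3-bromo-1-(trimethylsilyl)prop-1-yne | C[Si](C)(C)C#CCBr | starting material
5 | potassium enolate from 3 | COC(=O)C(C)(C)[C@@H]1C[C@@H](C(C)=C)CC([O-])=C1C.[K+] | intermediate
6 | methyl 2-methyl-2-{(1R,2S,5R)-2-methyl-3-oxo-5-(prop-1-en-2-yl)-2-[3-(trimethylsilyl)prop-2-yn-1-yl]cyclohexyl}propanoate | COC(=O)C(C)(C)[C@@H]1C[C@@H](C(C)=C)CC(=O)[C@@]1(C)CC#C[Si](C)(C)C | intermediate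
7 | 1-hydroperoxy-1-methoxyethyl analogue of 6 (peroxyketal carbon undefined) | COC(=O)C(C)(C)[C@@H]1C[C@@H](C(C)(OC)OO)CC(=O)[C@@]1(C)CC#C[Si](C)(C)C | intermediate
8 | methyl 2-methyl-2-{(1R,2S)-2-methyl-3-oxo-2-[3-(trimethylsilyl)prop-2-yn-1-yl]cyclohexyl}propanoate | COC(=O)C(C)(C)[C@@H]1CCCC(=O)[C@@]1(C)CC#C[Si](C)(C)C | intermediate
9 | methyl 2-methyl-2-[(1R,2S)-2-methyl-3-oxo-2-(prop-2-yn-1-yl)cyclohexyl]propanoate | COC(=O)C(C)(C)[C@@H]1CCCC(=O)[C@@]1(C)CC#C | intermediate
10 | methyl 2-methyl-2-[(1R,2S)-2-methyl-3-oxo-2-(prop-2-en-1-yl)cyclohexyl]propanoate | COC(=O)C(C)(C)[C@@H]1CCCC(=O)[C@@]1(C)CC=C | intermediate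
11 | (2S,3S)-3-(1-hydroxy-2-methylpropan-2-yl)-2-methyl-2-(prop-2-en-1-yl)cyclohexan-1-ol, both C1 epimers | OCC(C)(C)[C@@H]1CCCC(O)[C@@]1(C)CC=C | intermediate
12 | 2-methyl-2-[(1S,2S)-2-methyl-3-oxo-2-(prop-2-en-1-yl)cyclohexyl]propanal | O=CC(C)(C)[C@@H]1CCCC(=O)[C@@]1(C)CC=C | intermediate
13 | (2S,3S)-2-methyl-3-(2-methylbut-3-en-2-yl)-2-(prop-2-en-1-yl)cyclohexan-1-one | O=C1CCC[C@@H](C(C)(C)C=C)[C@]1(C)CC=C | intermediate
14 | (4aS,8aS)-5,5,8a-trimethyl-3,4,4a,5,8,8a-hexahydronaphthalen-1(2H)-one | O=C1CCC[C@H]2C(C)(C)C=CC[C@]12C | intermediate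
15 | lithium enolate of 14 | [Li+].[O-]C1=CCC[C@H]2C(C)(C)C=CC[C@]12C | intermediate
16 | (2R,4aS,8aS)-2,5,5,8a-tetramethyl-3,4,4a,5,8,8a-hexahydronaphthalen-1(2H)-one | O=C1[C@H](C)CC[C@H]2C(C)(C)C=CC[C@]12C | intermediate
17 | potassium enolate of 16 | [K+].[O-]C1=C(C)CC[C@H]2C(C)(C)C=CC[C@]12C | intermediate
18 | (2R,4aS,8aS)-2-hydroxy-2,5,5,8a-tetramethyl-3,4,4a,5,8,8a-hexahydronaphthalen-1(2H)-one | O=C1[C@](C)(O)CC[C@H]2C(C)(C)C=CC[C@]12C | intermediate
19 | (2R,4aS,8aS)-2,5,5,8a-tetramethyl-2-(triethylsilyloxy)-3,4,4a,5,8,8a-hexahydronaphthalen-1(2H)-one | O=C1[C@](C)(O[Si](CC)(CC)CC)CC[C@H]2C(C)(C)C=CC[C@]12C | intermediate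
20 | methyl hydrogen (R)-3-methylglutarate | C[C@H](CC(O)=O)CC(=O)OC | starting material
21 | methyl (3R)-5-hydroxy-3-methylpentanoate | C[C@H](CCO)CC(=O)OC | intermediate
22 | methyl (3R)-5-(tert-butyldimethylsilyloxy)-3-methylpentanoate | C[C@H](CCO[Si](C)(C)C(C)(C)C)CC(=O)OC | intermediate
23 | (3S)-5-(tert-butyldimethylsilyloxy)-3-methylpentan-1-ol | C[C@H](CCO[Si](C)(C)C(C)(C)C)CCO | intermediate
24 | tert-butyl{[(3R)-5-iodo-3-methylpentyl]oxy}dimethylsilane | C[C@H](CCO[Si](C)(C)C(C)(C)C)CCI | intermediate
25 | alkyllithium from 24 | C[C@H](CCO[Si](C)(C)C(C)(C)C)CC[Li] | intermediate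
26 | alkylcerium dichloride from 25 | C[C@H](CCO[Si](C)(C)C(C)(C)C)CC[Ce](Cl)Cl | intermediate
27 | (13S)-15-(tert-butyldimethylsilyloxy)-8α-(triethylsilyloxy)-9-epi-labd-2-en-9β-ol | C[C@@H](CC[C@@]1(O)[C@@]2(C)CC=CC(C)(C)[C@@H]2CC[C@@]1(C)O[Si](CC)(CC)CC)CCO[Si](C)(C)C(C)(C)C | intermediate
28 | 9-chlorosulfite of 27 | C[C@@H](CC[C@@]1(OS(=O)Cl)[C@@]2(C)CC=CC(C)(C)[C@@H]2CC[C@@]1(C)O[Si](CC)(CC)CC)CCO[Si](C)(C)C(C)(C)C | intermediate
29 | (13S)-15-(tert-butyldimethylsilyloxy)-8α-(triethylsilyloxy)labda-2,9(11)-diene, E/Z mixture | C[C@@H](CC=C1[C@@]2(C)CC=CC(C)(C)[C@@H]2CC[C@@]1(C)O[Si](CC)(CC)CC)CCO[Si](C)(C)C(C)(C)C | intermediate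
30 | (13S)-labda-2,9(11)-diene-8α,15-diol, E/Z mixture | C[C@@H](CC=C1[C@@]2(C)CC=CC(C)(C)[C@@H]2CC[C@@]1(C)O)CCO | intermediate
31 | (13S)-labdane-8α,15-diol | C[C@@H](CC[C@@H]1[C@@]2(C)CCCC(C)(C)[C@@H]2CC[C@@]1(C)O)CCO | intermediate
32 | (13S)-8α-hydroxylabdan-15-al | C[C@@H](CC[C@@H]1[C@@]2(C)CCCC(C)(C)[C@@H]2CC[C@@]1(C)O)CC=O | intermediate
33 | (13S)-8α-hydroxylabdan-15-oic acid | C[C@@H](CC[C@@H]1[C@@]2(C)CCCC(C)(C)[C@@H]2CC[C@@]1(C)O)CC(=O)O | intermediate
34 | (13S)-8α-formyloxylabdan-15-oic acid (5S,8R,9R,10S,13S) | C[C@@H](CC[C@@H]1[C@@]2(C)CCCC(C)(C)[C@@H]2CC[C@@]1(C)OC=O)CC(=O)O | target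

**Step count**
- Total step count: 22.
- Longest linear sequence: 18 steps from 1 (steps 1–12 and 17–22).
- Side-chain branch: 4 steps (13–16).

**Steps most likely to fail**

**Step 9.** Addition of the C2 alkylidene to the neopentyl vinyl group may be slower than intermolecular metathesis at the allyl group or than hydride-induced alkene migration. This is more likely if the chair with both arms axial is strongly populated.

The fallback keeps the C2=C3 metathesis but reverses the direction of closure by a relay. It sets out from 12. Wittig reaction with the ylide from hex-5-en-1-yl(triphenyl)phosphonium bromide and KN(SiMe3)2 gives the relay triene (2S,3S)-2-methyl-3-[(3Z)-2-methylnona-3,8-dien-2-yl]-2-(prop-2-en-1-yl)cyclohexan-1-one F1. The same ruthenium catalyst enters at the unhindered terminal alkene of the relay chain and expels cyclopentene, which places it on C3. From there it closes onto the unhindered allyl group. The fallback comes back to the route at 14.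

**Step 17.** Both faces of the C9 carbonyl are screened. Addition may therefore lose against thermal decay of the organocerium reagent, hydride transfer to the carbonyl, or silyl migration in the alkoxide.

The fallback makes C9–C11 on an sp2 carbon and brings in the C8 oxygen afterwards. It sets out from 16.
- Enolisation with KN(SiMe3)2 and trapping with PhN(SO2CF3)2 gives the enol triflate F2.
- Alkyllithium 25 is transmetalated with ZnCl2 to the alkylzinc chloride F3.
- Negishi coupling of the two (PdCl2(dppf), LiCl, THF–NMP, 60 °C) gives the tetrasubstituted alkene (13S)-15-(tert-butyldimethylsilyloxy)labda-2,8-diene F4.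
- A Schenck ene reaction (O2, tetraphenylporphyrin, light, CH2Cl2, 0 °C) should attack the α face. It should abstract a C11 hydrogen, which is geminal to the bulky C10, so that oxygen ends on C8 in the 8α-hydroperoxide F5.
- PPh3 reduces F5 to the allylic alcohol (13S)-15-(tert-butyldimethylsilyloxy)labda-2,9(11)-dien-8α-ol F6.
- Bu4NF then removes the silyl group, and the fallback comes back to the route at 30.

**Step 18.** Ionisation at C9 may run ahead of proton loss from C11. It would be followed by a pinacol-type 1,2-shift from C8, driven by the neighbouring silyloxy oxygen.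

The fallback avoids both the cation and the alkene by radical deoxygenation. It sets out from 27.
- Deprotonation with n-BuLi at −78 °C and acylation with methyl chlorooxoacetate gives the methyl oxalate F7.
- Bu3SnH with azobisisobutyronitrile in refluxing toluene generates the tertiary C9 radical. This radical should take hydrogen on the open α face and give (13S)-15-(tert-butyldimethylsilyloxy)-8α-(triethylsilyloxy)labd-2-ene F8.
- Bu4NF gives (13S)-labd-2-ene-8α,15-diol F9.
- Hydrogenation over Pd/C in EtOAc saturates C2=C3, and the fallback comes back to the route at 31.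

**Further compounds**
F1 | step 9 | (2S,3S)-2-methyl-3-[(3Z)-2-methylnona-3,8-dien-2-yl]-2-(prop-2-en-1-yl)cyclohexan-1-one | O=C1CCC[C@@H](C(C)(C)/C=C\CCCC=C)[C@]1(C)CC=C
F2 | step 17 | (4aS,8aS)-2,5,5,8a-tetramethyl-3,4,4a,5,8,8a-hexahydronaphthalen-1-yl trifluoromethanesulfonate | O=S(=O)(OC1=C(C)CC[C@H]2C(C)(C)C=CC[C@]12C)C(F)(F)F
F3 | step 17 | 5-(tert-butyldimethylsilyloxy)-3-methylpentylzinc chloride (C13 as in 24) | C[C@H](CCO[Si](C)(C)C(C)(C)C)CC[Zn]Cl
F4 | step 17 | (13S)-15-(tert-butyldimethylsilyloxy)labda-2,8-diene | C[C@@H](CCC1=C(C)CC[C@H]2C(C)(C)C=CC[C@]12C)CCO[Si](C)(C)C(C)(C)C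
F5 | step 17 | (13S)-15-(tert-butyldimethylsilyloxy)-8α-hydroperoxylabda-2,9(11)-diene | C[C@@H](CC=C1[C@@]2(C)CC=CC(C)(C)[C@@H]2CC[C@@]1(C)OO)CCO[Si](C)(C)C(C)(C)C
F6 | step 17 | (13S)-15-(tert-butyldimethylsilyloxy)labda-2,9(11)-dien-8α-ol | C[C@@H](CC=C1[C@@]2(C)CC=CC(C)(C)[C@@H]2CC[C@@]1(C)O)CCO[Si](C)(C)C(C)(C)C
F7 | step 18 | 9-(methyl oxalate) of 27 | C[C@@H](CC[C@@]1(OC(=O)C(=O)OC)[C@@]2(C)CC=CC(C)(C)[C@@H]2CC[C@@]1(C)O[Si](CC)(CC)CC)CCO[Si](C)(C)C(C)(C)C
F8 | step 18 | (13S)-15-(tert-butyldimethylsilyloxy)-8α-(triethylsilyloxy)labd-2-ene | C[C@@H](CC[C@@H]1[C@@]2(C)CC=CC(C)(C)[C@@H]2CC[C@@]1(C)O[Si](CC)(CC)CC)CCO[Si](C)(C)C(C)(C)C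
F9 | step 18 | (13S)-labd-2-ene-8α,15-diol | C[C@@H](CC[C@@H]1[C@@]2(C)CC=CC(C)(C)[C@@H]2CC[C@@]1(C)O)CCO
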